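**Retrosynthetic overview**

1. The last step only removes four MOM groups from flavanone 18. Rings A and B are bought (phloroglucinol, 3,4-dihydroxyacetophenone); ring C is the only ring made.
2. Ring C is opened at O1–C8a and C4–C4a. Ring A becomes a 3,5-bis(OMOM)-4-alkenyl aryne (from ortho-silylaryl triflate 11); C2–C3–C4 with ring B becomes the (S)-β-silyloxy ester 16. One fluoride-triggered aryne annulation joins them.
3. Enabling feature: O1 and the C4 carbonyl sit on adjacent ring-A carbons (C8a, C4a), an aryne retron. The C5 oxygen next to C4a polarises the aryne so the alkoxide adds at C8a, and the O1–C2–C3–C4 chain holds the ester where the C4a anion closes a six-membered ring.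
4. Triflate 11 comes from a mirror-symmetric phloroglucinol ether by two directed ortho-metalations; the side chain and its (S)-centre come from (S)-citronellal by aryllithium addition and dehydration.
5. C2 is set by asymmetric transfer hydrogenation of β-keto ester 14 and carried through the key step with its C–O bond intact.

Key step: step 12

Remark: the carbinol carbon made in step 3 is left uncontrolled because step 4 removes it; commercial (S)-citronellal is assumed to be of sufficient enantiomeric purity.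

**Route**

Step 1
Reactants: 1 phloroglucinol (benzene-1,3,5-triol)
Product: 2 3,5-bis(methoxymethoxy)phenol
Conditions: MOMCl (2 equiv), i-Pr2NEt, DMF, 0 °C to rt; chromatography, mono-ether recycled
Reagents that add atoms: chloromethyl methyl ether (MOMCl), COCCl
Why: O-alkylation of the phenoxide by the α-chloro ether; the threefold symmetry of 1 makes the bis-ether a single compound, to be separated from the statistical mixture.

Step 2
Reactants: 2 3,5-bis(methoxymethoxy)phenol
Product: 3 [3,5-bis(methoxymethoxy)phenoxy]triisopropylsilane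
Conditions: TIPSCl, imidazole, DMF, rt
Reagents that add atoms: chlorotriisopropylsilane (TIPSCl), CC(C)[Si](Cl)(C(C)C)C(C)C
Why: Silylation of the remaining phenol; the bulky, poorly coordinating TIPS ether withstands alkyllithiums and keeps the next metalation away from its own ortho positions.

Step 3
Reactants: 3 [3,5-bis(methoxymethoxy)phenoxy]triisopropylsilane, 4 (S)-citronellal [(3S)-3,7-dimethyloct-6-enal]
Product: 6 (1RS,3S)-1-[2,6-bis(methoxymethoxy)-4-(triisopropylsilyloxy)phenyl]-3,7-dimethyloct-6-en-1-ol, via aryllithium 5 (not isolated)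
Conditions: n-BuLi, THF, 0 °C; then 4, −78 °C to 0 °C; H2O
Reagents that add atoms: none
Why: Directed ortho-metalation at the C–H between the two OMOM groups (cooperative chelation) followed by 1,2-addition of the aryllithium to the aldehyde; the carbinol centre forms without control and is erased in step 4, while the C3 centre of 4 is β to the carbonyl and cannot epimerise by enolisation.

Step 4
Reactants: 6 (1RS,3S)-1-[2,6-bis(methoxymethoxy)-4-(triisopropylsilyloxy)phenyl]-3,7-dimethyloct-6-en-1-ol
Product: 7 {4-[(1E,3S)-3,7-dimethylocta-1,6-dien-1-yl]-3,5-bis(methoxymethoxy)phenoxy}triisopropylsilane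
Conditions: Burgess reagent, toluene, 50 °C
Reagents that add atoms: none
Why: Burgess dehydration (syn-elimination of the sulfamate ester): only C2 of the chain carries β-hydrogens so only the styrene can form, the E isomer is favoured because the Z transition state presses the chain against the 2,6-disubstituted ring, and the non-acidic medium is chosen to limit cation–olefin cyclisation onto the trisubstituted alkene.

Step 5
Reactants: 7 {4-[(1E,3S)-3,7-dimethylocta-1,6-dien-1-yl]-3,5-bis(methoxymethoxy)phenoxy}triisopropylsilane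
Product: 9 {4-[(1E,3S)-3,7-dimethylocta-1,6-dien-1-yl]-3,5-bis(methoxymethoxy)-2-(trimethylsilyl)phenoxy}triisopropylsilane, via aryllithium 8 (not isolated)
Conditions: s-BuLi, TMEDA, THF, −78 °C; then TMSCl, −78 °C to 0 °C
Reagents that add atoms: chlorotrimethylsilane (TMSCl), C[Si](C)(C)Cl
Why: Directed ortho-metalation (OMOM-directed) at one of the two equivalent remaining ring C–H bonds and silyl quench; the mirror symmetry of 7 makes the site unambiguous and the low temperature should spare the styrene and prevent O-to-C migration of the TIPS group.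

Step 6
Reactants: 9 {4-[(1E,3S)-3,7-dimethylocta-1,6-dien-1-yl]-3,5-bis(methoxymethoxy)-2-(trimethylsilyl)phenoxy}triisopropylsilane
Product: 10 4-[(1E,3S)-3,7-dimethylocta-1,6-dien-1-yl]-3,5-bis(methoxymethoxy)-2-(trimethylsilyl)phenol
Conditions: TBAF, AcOH, THF, 0 °C
Reagents that add atoms: none
Why: Fluoride cleaves the aryl O–Si bond far faster than the aryl C–SiMe3 bond, which has no ortho leaving group at this stage; acetic acid buffers the phenoxide.

Step 7
Reactants: 10 4-[(1E,3S)-3,7-dimethylocta-1,6-dien-1-yl]-3,5-bis(methoxymethoxy)-2-(trimethylsilyl)phenol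
Product: 11 4-[(1E,3S)-3,7-dimethylocta-1,6-dien-1-yl]-3,5-bis(methoxymethoxy)-2-(trimethylsilyl)phenyl trifluoromethanesulfonate
Conditions: PhNTf2, DBU, MeCN, rt to 40 °C
Reagents that add atoms: N-phenylbis(trifluoromethanesulfonimide) (PhNTf2), O=S(=O)(N(c1ccccc1)S(=O)(=O)C(F)(F)F)C(F)(F)F
Why: O-sulfonylation of the hindered phenoxide with a mild triflyl donor, the usual last step toward an ortho-silylaryl triflate aryne precursor.

Step 8
Reactants: 12 3,4-dihydroxyacetophenone
Product: 13 3,4-bis(methoxymethoxy)acetophenone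
Conditions: MOMCl, i-Pr2NEt, CH2Cl2, 0 °C to rt
Reagents that add atoms: chloromethyl methyl ether (MOMCl), COCCl
Why: O-alkylation of both catechol hydroxyls by the α-chloro ether.

Step 9
Reactants: 13 3,4-bis(methoxymethoxy)acetophenone
Product: 14 methyl 3-[3,4-bis(methoxymethoxy)phenyl]-3-oxopropanoate
Conditions: NaH, (MeO)2CO, THF, reflux; AcOH quench
Reagents that add atoms: dimethyl carbonate, COC(=O)OC
Why: Crossed Claisen condensation of the methyl ketone enolate with dimethyl carbonate, driven by formation of the stabilised β-keto ester enolate.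

Step 10
Reactants: 14 methyl 3-[3,4-bis(methoxymethoxy)phenyl]-3-oxopropanoate
Product: 15 methyl (3S)-3-[3,4-bis(methoxymethoxy)phenyl]-3-hydroxypropanoate
Conditions: RuCl[(S,S)-TsDPEN](p-cymene) (1 mol %), HCO2H/Et3N (1:1), DMF, 40 °C
Reagents that add atoms: none
Why: Noyori–Ikariya asymmetric transfer hydrogenation of an aryl ketone, in which the (S,S)-catalyst should deliver hydride to the face that gives (S)-1-arylalkanols (aryl–arene CH–π contact in the transition state), here the (3S)-alcohol; the near-neutral formate medium spares the MOM ethers.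

Step 11
Reactants: 15 methyl (3S)-3-[3,4-bis(methoxymethoxy)phenyl]-3-hydroxypropanoate
Product: 16 methyl (3S)-3-[3,4-bis(methoxymethoxy)phenyl]-3-(trimethylsilyloxy)propanoate
Conditions: HMDS, TMSCl (cat.), CH2Cl2, rt; evaporation, used crude
Reagents that add atoms: hexamethyldisilazane (HMDS), C[Si](C)(C)N[Si](C)(C)C
Why: Silylation of the secondary alcohol removes the only O–H from the key step and turns the oxygen into a fluoride-triggered latent alkoxide; the only by-product is volatile, so the labile ether needs no aqueous work-up.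

Step 12
Reactants: 11 4-[(1E,3S)-3,7-dimethylocta-1,6-dien-1-yl]-3,5-bis(methoxymethoxy)-2-(trimethylsilyl)phenyl trifluoromethanesulfonate, 16 methyl (3S)-3-[3,4-bis(methoxymethoxy)phenyl]-3-(trimethylsilyloxy)propanoate
Product: 18 (2S)-2-[3,4-bis(methoxymethoxy)phenyl]-6-[(1E,3S)-3,7-dimethylocta-1,6-dien-1-yl]-5,7-bis(methoxymethoxy)-2,3-dihydro-4H-chromen-4-one, via aryne 17 (not isolated)
Conditions: CsF (3 equiv), 18-crown-6 (cat.), THF, 25–40 °C; 16 added slowly to 11 (1.3 equiv)
Reagents that add atoms: none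
Why: Proposed new method: fluoride cleaves the C–Si bond of 11 with loss of triflate to give aryne 17 and also unmasks the alkoxide of 16, which adds to the aryne carbon remote from the C5 oxygen (future C8a); the aryl anion left at C4a, next to OMOM, then attacks the methyl ester six atoms away and expels methoxide, which desilylates further 16 and so relays the chain. The closest known reaction type is the fluoride-mediated annulation of arynes with salicylate esters to xanthones (O-addition, then acyl substitution by the aryl anion), together with aryne acyl-alkylation; the new element is an aliphatic β-silyloxy ester as the O/C(=O) donor. Ring C closes by 6-exo-trig acyl substitution at C4–C4a after intermolecular O1–C8a bond formation. No stereocentre is created: C2 comes from 16 with its C–O bond untouched, so its configuration should be retained. The step needs regioselective addition to the unsymmetrical aryne, which the inductive and distortion effect of the C5 OMOM group secures, and acylation of the aryl anion in preference to protonation, which the silyl ether (no O–H), the aprotic solvent and the six-membered transition state secure. Slow addition of 16 and a sparingly soluble fluoride keep the free alkoxide concentration low, to limit retro-aldol cleavage and base-induced ring-opening of the product.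

Step 13
Reactants: 18 (2S)-2-[3,4-bis(methoxymethoxy)phenyl]-6-[(1E,3S)-3,7-dimethylocta-1,6-dien-1-yl]-5,7-bis(methoxymethoxy)-2,3-dihydro-4H-chromen-4-one
Product: 20 (2S)-2-(3,4-dihydroxyphenyl)-6-[(1E,3S)-3,7-dimethylocta-1,6-dien-1-yl]-5,7-dihydroxy-2,3-dihydro-4H-chromen-4-one, via tetrakis(trimethylsilyl) ether 19 (not isolated)
Conditions: TMSOTf, 2,2'-bipyridyl, MeCN, 0 °C to rt; then H2O, rt
Reagents that add atoms: none
Why: Silyl triflate–bipyridyl cleavage of aryl MOM ethers, in which the bipyridyl-bound silyl cation converts each ArOCH2OMe into ArOSiMe3 and water then hydrolyses the silyl ethers; no free Brønsted acid or base is present, so the diene (prone to cation–olefin cyclisation onto ring A) and the base-labile C2 centre should survive.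

**Compound list**

1 | phloroglucinol | Oc1cc(O)cc(O)c1 | starting material
2 | 3,5-bis(methoxymethoxy)phenol | COCOc1cc(O)cc(OCOC)c1 | intermediate
3 | [3,5-bis(methoxymethoxy)phenoxy]triisopropylsilane | COCOc1cc(OCOC)cc(O[Si](C(C)C)(C(C)C)C(C)C)c1 | intermediate
4 | (S)-citronellal, (3S)-3,7-dimethyloct-6-enal | CC(C)=CCC[C@H](C)CC=O | starting material
5 | [2,6-bis(methoxymethoxy)-4-(triisopropylsilyloxy)phenyl]lithium | COCOc1cc(O[Si](C(C)C)(C(C)C)C(C)C)cc(OCOC)c1[Li] | intermediate
6 | (1RS,3S)-1-[2,6-bis(methoxymethoxy)-4-(triisopropylsilyloxy)phenyl]-3,7-dimethyloct-6-en-1-ol | CC(C)=CCC[C@H](C)CC(O)c1c(OCOC)cc(O[Si](C(C)C)(C(C)C)C(C)C)cc1OCOC | intermediate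
7 | {4-[(1E,3S)-3,7-dimethylocta-1,6-dien-1-yl]-3,5-bis(methoxymethoxy)phenoxy}triisopropylsilane | CC(C)=CCC[C@H](C)/C=C/c1c(OCOC)cc(O[Si](C(C)C)(C(C)C)C(C)C)cc1OCOC | intermediate
8 | {3-[(1E,3S)-3,7-dimethylocta-1,6-dien-1-yl]-2,4-bis(methoxymethoxy)-6-(triisopropylsilyloxy)phenyl}lithium | CC(C)=CCC[C@H](C)/C=C/c1c(OCOC)cc(O[Si](C(C)C)(C(C)C)C(C)C)c([Li])c1OCOC | intermediate
9 | {4-[(1E,3S)-3,7-dimethylocta-1,6-dien-1-yl]-3,5-bis(methoxymethoxy)-2-(trimethylsilyl)phenoxy}triisopropylsilane | CC(C)=CCC[C@H](C)/C=C/c1c(OCOC)cc(O[Si](C(C)C)(C(C)C)C(C)C)c([Si](C)(C)C)c1OCOC | intermediate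
10 | 4-[(1E,3S)-3,7-dimethylocta-1,6-dien-1-yl]-3,5-bis(methoxymethoxy)-2-(trimethylsilyl)phenol | CC(C)=CCC[C@H](C)/C=C/c1c(OCOC)cc(O)c([Si](C)(C)C)c1OCOC | intermediate
11 | 4-[(1E,3S)-3,7-dimethylocta-1,6-dien-1-yl]-3,5-bis(methoxymethoxy)-2-(trimethylsilyl)phenyl trifluoromethanesulfonate | CC(C)=CCC[C@H](C)/C=C/c1c(OCOC)cc(OS(=O)(=O)C(F)(F)F)c([Si](C)(C)C)c1OCOC | intermediate
12 | 3,4-dihydroxyacetophenone | CC(=O)c1ccc(O)c(O)c1 | starting material
13 | 3,4-bis(methoxymethoxy)acetophenone | CC(=O)c1ccc(OCOC)c(OCOC)c1 | intermediate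
14 | methyl 3-[3,4-bis(methoxymethoxy)phenyl]-3-oxopropanoate | COC(=O)CC(=O)c1ccc(OCOC)c(OCOC)c1 | intermediate
15 | methyl (3S)-3-[3,4-bis(methoxymethoxy)phenyl]-3-hydroxypropanoate | COC(=O)C[C@@H](c1ccc(OCOC)c(OCOC)c1)O | intermediate
16 | methyl (3S)-3-[3,4-bis(methoxymethoxy)phenyl]-3-(trimethylsilyloxy)propanoate | COC(=O)C[C@@H](c1ccc(OCOC)c(OCOC)c1)O[Si](C)(C)C | intermediate
17 | 4-[(1E,3S)-3,7-dimethylocta-1,6-dien-1-yl]-3,5-bis(methoxymethoxy)-1,2-didehydrobenzene (aryne) | CC(C)=CCC[C@H](C)/C=C/C1=C(OCOC)C#CC=C1OCOC | intermediate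
18 | (2S)-2-[3,4-bis(methoxymethoxy)phenyl]-6-[(1E,3S)-3,7-dimethylocta-1,6-dien-1-yl]-5,7-bis(methoxymethoxy)-2,3-dihydro-4H-chromen-4-one | CC(C)=CCC[C@H](C)/C=C/c1c(OCOC)cc2c(c1OCOC)C(=O)C[C@@H](c1ccc(OCOC)c(OCOC)c1)O2 | intermediate
19 | (2S)-2-[3,4-bis(trimethylsilyloxy)phenyl]-6-[(1E,3S)-3,7-dimethylocta-1,6-dien-1-yl]-5,7-bis(trimethylsilyloxy)-2,3-dihydro-4H-chromen-4-one | CC(C)=CCC[C@H](C)/C=C/c1c(O[Si](C)(C)C)cc2c(c1O[Si](C)(C)C)C(=O)C[C@@H](c1ccc(O[Si](C)(C)C)c(O[Si](C)(C)C)c1)O2 | intermediate
20 | (2S)-2-(3,4-dihydroxyphenyl)-6-[(1E,3S)-3,7-dimethylocta-1,6-dien-1-yl]-5,7-dihydroxy-2,3-dihydro-4H-chromen-4-one | CC(C)=CCC[C@H](C)/C=C/c1c(O)cc2c(c1O)C(=O)C[C@@H](c1ccc(O)c(O)c1)O2 | target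

**Step count**

Total: 13 steps. Longest linear sequence: 9 steps (steps 1–7, 12, 13).

**Steps most likely to fail**

Step 12 (proposed method). The aryl anion may take a proton from the α-CH2 of the ester, after which the enolate expels the aryloxide. The transient alkoxide may also undergo retro-aldol cleavage, or the product may ring-open under base and lose its C2 configuration. The fallback uses known chemistry and closes ring C by an intramolecular Mitsunobu etherification instead. It sets out from 14 and from aryllithium 8 (made from 7 as in step 5) and comes back at 18. Transfer hydrogenation of 14 with RuCl[(R,R)-TsDPEN](p-cymene) and HCO2H/Et3N should give methyl (3R)-3-[3,4-bis(methoxymethoxy)phenyl]-3-hydroxypropanoate F1. MeNH(OMe)·HCl with i-PrMgCl in THF should convert it into (3R)-3-[3,4-bis(methoxymethoxy)phenyl]-3-hydroxy-N-methoxy-N-methylpropanamide F2. After O-deprotonation with i-PrMgCl, F2 should acylate 8 at −78 °C to give (3R)-3-[3,4-bis(methoxymethoxy)phenyl]-1-{3-[(1E,3S)-3,7-dimethylocta-1,6-dien-1-yl]-2,4-bis(methoxymethoxy)-6-(triisopropylsilyloxy)phenyl}-3-hydroxypropan-1-one F3. TBAF/AcOH should free (3R)-3-[3,4-bis(methoxymethoxy)phenyl]-1-{3-[(1E,3S)-3,7-dimethylocta-1,6-dien-1-yl]-6-hydroxy-2,4-bis(methoxymethoxy)phenyl}-3-hydroxypropan-1-one F4. PPh3 and DIAD in THF at 0 °C should then close the O1–C2 bond with inversion at the benzylic carbon to give 18.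

Step 4. The activated benzylic alcohol may ionise and the cation may be captured by the trisubstituted alkene (cation–olefin cyclisation), or E/Z control may be poor. The fallback forms the styrene by cross-coupling, with no benzylic cation. It sets out from aryllithium 5 (made from 3 as in step 3) and from 4, and comes back at 7. Quenching 5 with 1,2-dibromoethane should give [4-bromo-3,5-bis(methoxymethoxy)phenoxy]triisopropylsilane F5. Condensation of 4 with TsNHNH2 in MeOH should give (3S)-3,7-dimethyloct-6-enal N-tosylhydrazone F6. Pd-catalysed cross-coupling of the N-tosylhydrazone with the aryl bromide (Barluenga coupling; Pd2(dba)3 as zerovalent palladium source, XPhos, LiOt-Bu, dioxane, 90 °C) proceeds by carbene formation, aryl migration and β-hydride elimination, and should give 7 directly as the E isomer.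

Step 5. Metalation next to the bulky silyl ether may be slow, and carbolithiation of the styrene or O-to-C silyl migration may compete. The fallback replaces the silyl ether by a strong carbamate directing group, which allows the milder n-BuLi. It sets out from 7 and comes back at 11. TBAF should give 4-[(1E,3S)-3,7-dimethylocta-1,6-dien-1-yl]-3,5-bis(methoxymethoxy)phenol F7. i-PrNCO with Et3N should give 4-[(1E,3S)-3,7-dimethylocta-1,6-dien-1-yl]-3,5-bis(methoxymethoxy)phenyl N-isopropylcarbamate F8. Transient N-silylation (TBSOTf, TMEDA), then n-BuLi/TMEDA at −78 °C and TMSCl, should give 4-[(1E,3S)-3,7-dimethylocta-1,6-dien-1-yl]-3,5-bis(methoxymethoxy)-2-(trimethylsilyl)phenyl N-isopropylcarbamate F9. Carbamate cleavage with Et2NH/DBU in MeCN at 40 °C, followed by PhNTf2 in the same flask, should give 11 (through 10, not isolated).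

**Further compounds**

F1 | step 12 | methyl (3R)-3-[3,4-bis(methoxymethoxy)phenyl]-3-hydroxypropanoate | COC(=O)C[C@H](c1ccc(OCOC)c(OCOC)c1)O
F2 | step 12 | (3R)-3-[3,4-bis(methoxymethoxy)phenyl]-3-hydroxy-N-methoxy-N-methylpropanamide | CON(C)C(=O)C[C@H](c1ccc(OCOC)c(OCOC)c1)O
F3 | step 12 | (3R)-3-[3,4-bis(methoxymethoxy)phenyl]-1-{3-[(1E,3S)-3,7-dimethylocta-1,6-dien-1-yl]-2,4-bis(methoxymethoxy)-6-(triisopropylsilyloxy)phenyl}-3-hydroxypropan-1-one | CC(C)=CCC[C@H](C)/C=C/c1c(OCOC)cc(O[Si](C(C)C)(C(C)C)C(C)C)c(C(=O)C[C@H](c2ccc(OCOC)c(OCOC)c2)O)c1OCOC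
F4 | step 12 | (3R)-3-[3,4-bis(methoxymethoxy)phenyl]-1-{3-[(1E,3S)-3,7-dimethylocta-1,6-dien-1-yl]-6-hydroxy-2,4-bis(methoxymethoxy)phenyl}-3-hydroxypropan-1-one | CC(C)=CCC[C@H](C)/C=C/c1c(OCOC)cc(O)c(C(=O)C[C@H](c2ccc(OCOC)c(OCOC)c2)O)c1OCOC
F5 | step 4 | [4-bromo-3,5-bis(methoxymethoxy)phenoxy]triisopropylsilane | COCOc1cc(O[Si](C(C)C)(C(C)C)C(C)C)cc(OCOC)c1Br
F6 | step 4 | (3S)-3,7-dimethyloct-6-enal N-tosylhydrazone | CC(C)=CCC[C@H](C)CC=NNS(=O)(=O)c1ccc(C)cc1
F7 | step 5 | 4-[(1E,3S)-3,7-dimethylocta-1,6-dien-1-yl]-3,5-bis(methoxymethoxy)phenol | CC(C)=CCC[C@H](C)/C=C/c1c(OCOC)cc(O)cc1OCOC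
F8 | step 5 | 4-[(1E,3S)-3,7-dimethylocta-1,6-dien-1-yl]-3,5-bis(methoxymethoxy)phenyl N-isopropylcarbamate | CC(C)=CCC[C@H](C)/C=C/c1c(OCOC)cc(OC(=O)NC(C)C)cc1OCOC
F9 | step 5 | 4-[(1E,3S)-3,7-dimethylocta-1,6-dien-1-yl]-3,5-bis(methoxymethoxy)-2-(trimethylsilyl)phenyl N-isopropylcarbamate | CC(C)=CCC[C@H](C)/C=C/c1c(OCOC)cc(OC(=O)NC(C)C)c([Si](C)(C)C)c1OCOC
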